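Ring A is built last instead of being bought. Its C5–C6–C7–C8 edge carries OH, H, OMe and prenyl in the very order found in the extended enol ether of γ-prenylated methyl acetoacetate, and C4a=C8a is the enone alkene of ring C. The target is therefore cut at C8–C8a and C4a–C5. One [4+2] cycloaddition of that vinylketene acetal to an enantiopure trans-2-aryl-3-silyloxy-2,3-dihydropyran-4-one with a phenylsulfinyl group on the future C4a makes both bonds and the ring; loss of PhSOH and MeOSiMe3 aromatises in the same flask. C2 and C3 are set beforehand, and both hydroxyls travel as TBS ethers, so one fluoride step finishes.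

Key step: step 10

Remark on numbering: monocyclic compounds use pyranone numbering (O1, C2 aryl, C3 oxygen, C4 carbonyl, C5, C6). Bicyclic compounds use flavanone numbering, in which pyranone C5 and C6 become C4a and C8a. TBS = tert-butyldimethylsilyl.

Remark on descriptors: (2S) in compound 5 and (2R) in all 3-oxygenated compounds describe the same spatial arrangement, because C3 outranks the aryl group once it carries oxygen.

Assumption on the sense of induction: the complex made from Ti(OiPr)4 and (S)-BINOL is taken to send carbon nucleophiles to the Si face of aromatic aldehydes, as in the related allylation. If a first run shows the opposite sense, the equally available (R)-BINOL is used.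

Step 1
Reactants: 1 4-hydroxybenzaldehyde
Product: 2 4-(tert-butyldimethylsilyloxy)benzaldehyde
Conditions: TBSCl, imidazole, DMF, rt
Reagents that add atoms: tert-butyldimethylsilyl chloride, CC(C)(C)[Si](C)(C)Cl
Why: Imidazole-promoted silyl ether protection of a phenol, giving a group that is a weaker donor than an alkyl or acetal ether and that leaves together with the C3 silyl ether in step 11.

Step 2
Reactants: 2 4-(tert-butyldimethylsilyloxy)benzaldehyde; 3 Danishefsky's diene, (E)-1-methoxy-3-(trimethylsilyloxy)buta-1,3-diene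
Product: 5 (2S)-2-[4-(tert-butyldimethylsilyloxy)phenyl]-2,3-dihydro-4H-pyran-4-one, via Mukaiyama aldol adduct 4 (not isolated)
Conditions: Ti(OiPr)4 (10 mol %), (S)-BINOL (20 mol %), 4 Å MS, Et2O, −20 °C; then TFA, CH2Cl2, 0 °C
Reagents that add atoms: none
Why: Catalytic enantioselective hetero-Diels–Alder reaction in its Mukaiyama aldol/cyclisation form, in which the chiral complex of Ti(OiPr)4 and (S)-BINOL should leave only the Si face of the bound aldehyde open to the diene terminus and so set C2, after which TFA closes the ring by addition–elimination with loss of methanol.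

Step 3
Reactants: 5 (2S)-2-[4-(tert-butyldimethylsilyloxy)phenyl]-2,3-dihydro-4H-pyran-4-one
Product: 7 (2R,3R)-2-[4-(tert-butyldimethylsilyloxy)phenyl]-3-hydroxy-2,3-dihydro-4H-pyran-4-one (2,3-trans), via sodium enolate 6 (not isolated)
Conditions: NaN(SiMe3)2, THF, −78 °C; 2-(phenylsulfonyl)-3-phenyloxaziridine, −78 °C; AcOH quench at −78 °C
Reagents that add atoms: 2-(phenylsulfonyl)-3-phenyloxaziridine, O=S(=O)(c1ccccc1)N1OC1c1ccccc1
Why: Davis oxidation of the kinetic cross-conjugated enolate, in which C3 is the only acidic carbon and the oxaziridine should approach anti to the neighbouring C2 aryl group to set 3R (trans, also the more stable diequatorial isomer), while the low temperature and cold acidic quench guard against ring opening by loss of O1.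

Step 4
Reactants: 7 (2R,3R)-2-[4-(tert-butyldimethylsilyloxy)phenyl]-3-hydroxy-2,3-dihydro-4H-pyran-4-one
Product: 8 (2R,3R)-3-(tert-butyldimethylsilyloxy)-2-[4-(tert-butyldimethylsilyloxy)phenyl]-2,3-dihydro-4H-pyran-4-one
Conditions: TBSCl, imidazole, DMF, rt
Reagents that add atoms: tert-butyldimethylsilyl chloride, CC(C)(C)[Si](C)(C)Cl
Why: Silyl ether protection of a secondary α-hydroxy ketone under conditions too weakly basic to enolise C3, so both stereocentres are kept.

Step 5
Reactants: 8 (2R,3R)-3-(tert-butyldimethylsilyloxy)-2-[4-(tert-butyldimethylsilyloxy)phenyl]-2,3-dihydro-4H-pyran-4-one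
Product: 10 (2R,3R)-3-(tert-butyldimethylsilyloxy)-2-[4-(tert-butyldimethylsilyloxy)phenyl]-5-(phenylthio)-2,3-dihydro-4H-pyran-4-one, via chloro sulfide adduct 9 (not isolated)
Conditions: PhSH, NCS, CH2Cl2, 0 °C (forms PhSCl); add 8, −78 → 0 °C; then Et3N, 0 °C → rt
Reagents that add atoms: thiophenol, Sc1ccccc1
Why: α-Sulfenylation of an enone by sulfenyl chloride addition and dehydrochlorination, in which sulfur attacks the nucleophilic C5 of the vinylogous ester, chloride caps the oxocarbenium carbon C6, and Et3N removes the now doubly activated H-5 to restore the alkene.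

Step 6
Reactants: 10 (2R,3R)-3-(tert-butyldimethylsilyloxy)-2-[4-(tert-butyldimethylsilyloxy)phenyl]-5-(phenylthio)-2,3-dihydro-4H-pyran-4-one
Product: 11 (2R,3R)-3-(tert-butyldimethylsilyloxy)-2-[4-(tert-butyldimethylsilyloxy)phenyl]-5-(phenylsulfinyl)-2,3-dihydro-4H-pyran-4-one (both sulfur epimers, used together)
Conditions: mCPBA (1.0 equiv), CH2Cl2, −78 → −20 °C
Reagents that add atoms: 3-chloroperoxybenzoic acid, OOC(=O)c1cccc(Cl)c1
Why: Chemoselective sulfide-to-sulfoxide oxidation with one equivalent of peracid, to which the push–pull alkene is inert, at a stage where no prenyl group is present and where the new sulfur stereocentre does not matter because sulfur is expelled in step 10.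

Step 7
Reactants: 12 methyl acetoacetate; 13 prenyl bromide (1-bromo-3-methylbut-2-ene)
Product: 15 methyl 7-methyl-3-oxooct-6-enoate, via sodium lithium dianion 14 (not isolated)
Conditions: NaH, THF, 0 °C; n-BuLi, 0 °C; 13, 0 °C → rt; dilute HCl
Reagents that add atoms: none
Why: γ-Alkylation of the acetoacetate dianion, whose more basic terminal carbon displaces the primary allylic bromide by SN2 and so places the prenyl group on the future C8.

Step 8
Reactants: 15 methyl 7-methyl-3-oxooct-6-enoate
Product: 16 methyl (2E)-3-methoxy-7-methylocta-2,6-dienoate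
Conditions: HC(OMe)3, TsOH (cat.), MeOH, rt; K2CO3 quench; distil
Reagents that add atoms: trimethyl orthoformate, COC(OC)OC
Why: Acid-catalysed enol ether formation from a β-keto ester with an orthoester, which should give the more stable E isomer (methoxy trans to the ester) and fixes the future 7-OMe, while a trace of acid in anhydrous medium should leave the trisubstituted alkene alone.

Step 9
Reactants: 16 methyl (2E)-3-methoxy-7-methylocta-2,6-dienoate
Product: 18 (1Z,3Z)-1,3-dimethoxy-7-methyl-1-(trimethylsilyloxy)octa-1,3,6-triene (ketene acetal geometry of no consequence), via lithium dienolate 17 (not isolated)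
Conditions: LiN(iPr)2, THF, −78 °C; TMSCl, −78 °C → rt; pentane, filter, concentrate, use at once
Reagents that add atoms: chlorotrimethylsilane, C[Si](C)(C)Cl
Why: Kinetic γ-deprotonation of a β-methoxy enoate (the γ-CH2 lies cis to the ester and is reached by the ester-bound amide) and O-silylation of the extended enolate, the standard entry to vinylketene silyl acetals, with allylic strain expected to turn the prenyl-bearing CH2 outward (3Z) as the s-cis conformation requires.

Step 10
Reactants: 11 (2R,3R)-3-(tert-butyldimethylsilyloxy)-2-[4-(tert-butyldimethylsilyloxy)phenyl]-5-(phenylsulfinyl)-2,3-dihydro-4H-pyran-4-one; 18 (1Z,3Z)-1,3-dimethoxy-7-methyl-1-(trimethylsilyloxy)octa-1,3,6-triene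
Product: 22 (2R,3R)-3-(tert-butyldimethylsilyloxy)-2-[4-(tert-butyldimethylsilyloxy)phenyl]-5-hydroxy-7-methoxy-8-(3-methylbut-2-enyl)chroman-4-one, via cis-fused cycloadduct 19 (not isolated), via cyclohexadiene mixed acetal 20 (not isolated), via cross-conjugated dienone 21 (not isolated)
Conditions: 18 (2.5 equiv), PhMe (0.5 M), Ar, 25 → 90 °C; then SiO2, CH2Cl2, rt
Reagents that add atoms: none
Why: Proposed new method: the prenyl-bearing terminus of 18 (future C8, largest HOMO coefficient) should bond to C6 of 11 (future C8a), which is β to both the ketone and the sulfinyl group, while the ketene acetal carbon (future C5) closes onto the sulfur-bearing carbon (future C4a) in a concerted but strongly asynchronous intermolecular [4+2] cycloaddition that closes ring A as a six-membered carbocycle and gives 19. Both new bonds form on one face of the alkene, which leaves the C4a sulfoxide and H-8a on the same side of the ring fusion, and since H-8a is also the only β-hydrogen the five-centre thermal elimination of PhSOH has one outcome, the C4a=C8a alkene of 20, whose C5 mixed acetal then ejects MeOSiMe3 to give 21, which tautomerises through H-8 to the hydrogen-bonded 5-phenol 22. The closest known reaction type is the benzannulation of 1,1,3-trioxygenated dienes with 2-sulfinyl- or 2-halo-quinones and other doubly activated enones, in which the activating group and an alcohol are lost, but a β-alkoxy enone of the dihydropyranone class has not served in this role. No lasting stereocentre is made, because C4a, C5, C8 and C8a all end as sp2 carbons, so facial and endo/exo selectivity are irrelevant and C2 and C3 are spectators in a neutral medium. The step needs regioselectivity, which the matched polarity of the two partners secures, and retention of O1, which is secured because C4a of 19 is quaternary (no enolate from which O1 could leave) and because no base, fluoride or Lewis acid is present. O1 feeds electron density into the alkene and would make a plain dihydropyranone a poor dienophile, so the second acceptor on C5 is there to lower the LUMO again, and the 4'-silyl ether keeps the benzylic C2–O1 bond from ionising on heating.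

Step 11
Reactants: 22 (2R,3R)-3-(tert-butyldimethylsilyloxy)-2-[4-(tert-butyldimethylsilyloxy)phenyl]-5-hydroxy-7-methoxy-8-(3-methylbut-2-enyl)chroman-4-one
Product: 23 (2R,3R)-3,5-dihydroxy-2-(4-hydroxyphenyl)-7-methoxy-8-(3-methylbut-2-enyl)chroman-4-one (target)
Conditions: Et3N·3HF (excess), MeCN, rt → 40 °C
Reagents that add atoms: none
Why: Fluoride-induced cleavage of both silyl ethers with a slightly acidic HF source, which avoids phenoxide or enolate formation (and with it C2/C3 epimerisation or ring opening) and does not touch the prenyl alkene or the aryl methyl ether.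

Compound list
1 | 4-hydroxybenzaldehyde | O=Cc1ccc(O)cc1 | starting material
2 | 4-(tert-butyldimethylsilyloxy)benzaldehyde | O=Cc1ccc(O[Si](C)(C)C(C)(C)C)cc1 | intermediate
3 | Danishefsky's diene, (E)-1-methoxy-3-(trimethylsilyloxy)buta-1,3-diene | CO/C=C/C(=C)O[Si](C)(C)C | starting material
4 | Mukaiyama aldol adduct, (1E,5S)-5-[4-(TBSO)phenyl]-1-methoxy-5-(trimethylsilyloxy)pent-1-en-3-one (not isolated) | CO/C=C/C(=O)C[C@H](O[Si](C)(C)C)c1ccc(O[Si](C)(C)C(C)(C)C)cc1 | intermediate
5 | (2S)-2-[4-(TBSO)phenyl]-2,3-dihydro-4H-pyran-4-one | C1=CO[C@H](c2ccc(O[Si](C)(C)C(C)(C)C)cc2)CC1=O | intermediate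
6 | sodium enolate of 5, sodium (2S)-2-[4-(TBSO)phenyl]-2H-pyran-4-olate (not isolated) | C1=CO[C@H](c2ccc(O[Si](C)(C)C(C)(C)C)cc2)C=C1[O-].[Na+] | intermediate
7 | (2R,3R)-2-[4-(TBSO)phenyl]-3-hydroxy-2,3-dihydro-4H-pyran-4-one, 2,3-trans | C1=CO[C@H](c2ccc(O[Si](C)(C)C(C)(C)C)cc2)[C@@H](O)C1=O | intermediate
8 | (2R,3R)-3-(TBSO)-2-[4-(TBSO)phenyl]-2,3-dihydro-4H-pyran-4-one | C1=CO[C@H](c2ccc(O[Si](C)(C)C(C)(C)C)cc2)[C@@H](O[Si](C)(C)C(C)(C)C)C1=O | intermediate
9 | chloro sulfide adduct, (2R,3R)-6-chloro-5-(phenylthio)tetrahydropyran-4-one derivative of 8, C5 and C6 not assigned (not isolated) | C1(Sc2ccccc2)C(Cl)O[C@H](c2ccc(O[Si](C)(C)C(C)(C)C)cc2)[C@@H](O[Si](C)(C)C(C)(C)C)C1=O | intermediate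
10 | (2R,3R)-3-(TBSO)-2-[4-(TBSO)phenyl]-5-(phenylthio)-2,3-dihydro-4H-pyran-4-one | C1(Sc2ccccc2)=CO[C@H](c2ccc(O[Si](C)(C)C(C)(C)C)cc2)[C@@H](O[Si](C)(C)C(C)(C)C)C1=O | intermediate
11 | (2R,3R)-3-(TBSO)-2-[4-(TBSO)phenyl]-5-(phenylsulfinyl)-2,3-dihydro-4H-pyran-4-one, both sulfur epimers | C1(S(=O)c2ccccc2)=CO[C@H](c2ccc(O[Si](C)(C)C(C)(C)C)cc2)[C@@H](O[Si](C)(C)C(C)(C)C)C1=O | intermediate
12 | methyl acetoacetate | COC(=O)CC(C)=O | starting material
13 | prenyl bromide | CC(C)=CCBr | starting material
14 | sodium lithium dianion of methyl acetoacetate (not isolated) | C=C([O-])C=C([O-])OC.[Na+].[Li+] | intermediate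
15 | methyl 7-methyl-3-oxooct-6-enoate | COC(=O)CC(=O)CCC=C(C)C | intermediate
16 | methyl (2E)-3-methoxy-7-methylocta-2,6-dienoate | COC(=O)/C=C(/OC)CCC=C(C)C | intermediate
17 | lithium dienolate of 16 (not isolated) | CO/C([O-])=C/C(OC)=C/CC=C(C)C.[Li+] | intermediate
18 | (1Z,3Z)-1,3-dimethoxy-7-methyl-1-(trimethylsilyloxy)octa-1,3,6-triene | CO/C(O[Si](C)(C)C)=C/C(OC)=C/CC=C(C)C | intermediate
19 | cis-fused cycloadduct, sulfinyl on C4a and H-8a on the same face, drawn for addition anti to the C2 aryl group, C5, C8 and sulfur not assigned (not isolated) | COC1(O[Si](C)(C)C)C=C(OC)C(CC=C(C)C)[C@H]2O[C@H](c3ccc(O[Si](C)(C)C(C)(C)C)cc3)[C@@H](O[Si](C)(C)C(C)(C)C)C(=O)[C@@]12S(=O)c1ccccc1 | intermediate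
20 | cyclohexadiene mixed acetal after loss of PhSOH, C5 and C8 not assigned (not isolated) | COC1(O[Si](C)(C)C)C=C(OC)C(CC=C(C)C)C2=C1C(=O)[C@H](O[Si](C)(C)C(C)(C)C)[C@@H](c1ccc(O[Si](C)(C)C(C)(C)C)cc1)O2 | intermediate
21 | cross-conjugated dienone after loss of MeOSiMe3, C8 not assigned (not isolated) | O=C1C=C(OC)C(CC=C(C)C)C2=C1C(=O)[C@H](O[Si](C)(C)C(C)(C)C)[C@@H](c1ccc(O[Si](C)(C)C(C)(C)C)cc1)O2 | intermediate
22 | (2R,3R)-3-(TBSO)-2-[4-(TBSO)phenyl]-5-hydroxy-7-methoxy-8-prenylchroman-4-one | COc1cc(O)c2c(c1CC=C(C)C)O[C@H](c1ccc(O[Si](C)(C)C(C)(C)C)cc1)[C@@H](O[Si](C)(C)C(C)(C)C)C2=O | intermediate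
23 | (2R,3R)-3,5-dihydroxy-2-(4-hydroxyphenyl)-7-methoxy-8-prenylchroman-4-one | COc1cc(O)c2c(c1CC=C(C)C)O[C@H](c1ccc(O)cc1)[C@@H](O)C2=O | target

Total step count: 11. Longest linear sequence: 8 steps (steps 1–6, 10 and 11). The diene arm (steps 7–9) runs in parallel.

Steps most likely to fail

Step 10.
- Risk: The cycloaddition may be too slow because donation from O1 is not fully offset.
- Risk: The addition may turn stepwise, so that the resulting enolate expels O1 and opens ring C.
- Risk: Silicon may move from the ketene acetal to the sulfoxide oxygen and start a Pummerer-type diversion.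
- Fallback (known chemistry only): ring A is taken from an aromatic building block and ring C is closed by the chalcone epoxide route. It sets out from 13 and 1 and comes back at 23.
- Ring A ketone: commercial 2',6'-dihydroxy-4'-methoxyacetophenone is C-prenylated with 13 (KOH, MeOH) to 2,6-dihydroxy-4-methoxy-3-prenylacetophenone F1. Its less hindered 6-OH is methylated (Me2SO4, one equivalent, K2CO3, acetone) to 2-hydroxy-4,6-dimethoxy-3-prenylacetophenone F2. The remaining chelated phenol, the one next to the prenyl group and hence the future O1, is capped (NaH, MOMCl, DMF) as 4,6-dimethoxy-2-(methoxymethoxy)-3-prenylacetophenone F3.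
- Aldehyde: compound 1 is converted (MOMCl, iPr2NEt, CH2Cl2) into 4-(methoxymethoxy)benzaldehyde F4.
- Assembly: Claisen–Schmidt condensation of F3 with F4 (KOH, EtOH) gives the (E)-chalcone F5. Juliá–Colonna epoxidation (poly-L-leucine, urea·H2O2, DBU, THF) is a nucleophilic epoxidation that ignores the prenyl alkene and gives the (αR,βS)-epoxychalcone F6.
- Ring closure and end game: methanolic HCl removes both methoxymethyl groups and lets the single free 2'-phenol open the epoxide at the benzylic carbon with inversion. This gives (2R,3R)-3,4'-dihydroxy-5,7-dimethoxy-8-prenylflavanone F7. Chelation-directed cleavage of the methyl ether next to the carbonyl (MgI2, THF, reflux) then gives 23.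

Step 3.
- Risk: The enolate may open by loss of O1, which would erase C2.
- Risk: The oxidant may show incomplete anti selectivity.
- Risk: The enolate may add to the sulfonimine that the oxidant leaves behind.
- Fallback: it sets out from 5 and comes back at 7. α'-Acetoxylation with Mn(OAc)3 (benzene, reflux, water removed) needs no free alkali enolate and is established on 2-substituted dihydropyranones with trans selectivity. It gives (2R,3R)-3-acetoxy-2-[4-(TBSO)phenyl]-2,3-dihydro-4H-pyran-4-one F8. Neutral transesterification of this activated α-keto acetate (Bu2SnO cat., MeOH, 50 °C), which spares the aryl silyl ether, frees 7.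

Step 5.
- Risk: The push–pull alkene may react sluggishly, so that sulfenylation of the silyloxyarene competes.
- Risk: Adventitious HCl may strip a silyl ether.
- Fallback: it sets out from 8 and comes back at 10. α-Iodination of the enone (I2, pyridine, CH2Cl2) gives (2R,3R)-3-(TBSO)-2-[4-(TBSO)phenyl]-5-iodo-2,3-dihydro-4H-pyran-4-one F9. Cross-coupling with Bu3SnSPh under Pd(PPh3)4 catalysis (PhMe, 80 °C) forms the C5–S bond in a neutral medium, without free thiolate that could add to C6.

Further compounds
F1 | step 10 | 2,6-dihydroxy-4-methoxy-3-prenylacetophenone | CC(=O)c1c(O)cc(OC)c(CC=C(C)C)c1O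
F2 | step 10 | 2-hydroxy-4,6-dimethoxy-3-prenylacetophenone | CC(=O)c1c(OC)cc(OC)c(CC=C(C)C)c1O
F3 | step 10 | 4,6-dimethoxy-2-(methoxymethoxy)-3-prenylacetophenone | CC(=O)c1c(OC)cc(OC)c(CC=C(C)C)c1OCOC
F4 | step 10 | 4-(methoxymethoxy)benzaldehyde | COCOc1ccc(C=O)cc1
F5 | step 10 | (E)-4',6'-dimethoxy-2',4-bis(methoxymethoxy)-3'-prenylchalcone | COCOc1ccc(/C=C/C(=O)c2c(OC)cc(OC)c(CC=C(C)C)c2OCOC)cc1
F6 | step 10 | (αR,βS)-epoxide of chalcone F5 | O=C(c1c(OC)cc(OC)c(CC=C(C)C)c1OCOC)[C@@H]1O[C@H]1c1ccc(OCOC)cc1
F7 | step 10 | (2R,3R)-3,4'-dihydroxy-5,7-dimethoxy-8-prenylflavanone | COc1cc(OC)c2c(c1CC=C(C)C)O[C@H](c1ccc(O)cc1)[C@@H](O)C2=O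
F8 | step 3 | (2R,3R)-3-acetoxy-2-[4-(TBSO)phenyl]-2,3-dihydro-4H-pyran-4-one | C1=CO[C@H](c2ccc(O[Si](C)(C)C(C)(C)C)cc2)[C@@H](OC(C)=O)C1=O
F9 | step 5 | (2R,3R)-3-(TBSO)-2-[4-(TBSO)phenyl]-5-iodo-2,3-dihydro-4H-pyran-4-one | C1(I)=CO[C@H](c2ccc(O[Si](C)(C)C(C)(C)C)cc2)[C@@H](O[Si](C)(C)C(C)(C)C)C1=O
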